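Starting material was left over in both earlier runs: the grey run levelled at 59.6% target and the ochre run at 30.5%, and I wanted to know what had stopped them.

in all of them: free catalyst 95 µM; impurity 56 µM
- grey: starting material 0.025 M; second substrate 0.050 M; coupling partner 0.045 M; run made earlier
- ochre: starting material 0.10 M; second substrate 0.050 M; coupling partner 0.045 M; run made earlier
- flask: starting material 0.050 M; second substrate 0.0500 M; coupling partner 0.0450 M; time 10 h

| run | time / h | target / % |
|---|---|---|
| grey | 0.833 | 38.2 |
| grey | 2.50 | 58.9 |
| grey | 4.00 | 59.8 |
| grey | 6.00 | 59.4 |
| grey | 10.0 | 59.9 |
| grey | 12.0 | 59.1 |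
| ochre | 2.00 | 30.7 |
| ochre | 4.00 | 30.1 |
| ochre | 6.00 | 31.1 |
| ochre | 8.00 | 30.3 |
| ochre | 10.0 | 30.2 |
| ochre | 12.0 | 30.4 |

(each reading ± 0.5 percentage points)

- a reading or a percentage of target counts all its forms, free or not
- the reaction counts as stopped when no species that holds the starting material changes by six tenths of a point or more over the second half of the time

- at 10 h, what has stopped the reaction, if anything has (the coupling partner has run out first / no working catalyst is left / it is still moving / forward and back rates have come level / all of the starting material has reacted)
- amount of target at 10 h, in percent of the starting material charged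

My first guess was one target per coupling partner until the partner ran out. But the plateaus were 0.0149 M and 0.0305 M, both below the partner's charge of 0.045 M. So I supposed that the second substrate competes for the partner, which would then still be the limiting reagent.

At any moment the two uses of the partner stand as s[starting material]/[second substrate], where s is the selectivity factor, the rate of each use per unit of its substrate, one over the other. As both substrates fall, this ratio drifts. With a and b the fractions left of starting material and second substrate, the drift integrates to:

a = b^s, so s = ln a / ln b

grey: a = 40.4%, b = 39.8%, s = 0.982

ochre: a = 69.5%, b = 70.9%, s = 1.06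

I took the mean, s = 1.02.

My objection was that a reversible step also fits two plateaus, given a fitted constant. But setting s to one, with nothing fitted, the charges give 60.0% and 30.0%, so the partner's charge comes back out of the readings. That persuaded me.

For the flask I set s to one, as the two runs allow; that alone makes a equal b, so the partner divides in proportion to the two charges and the yield is:

45.0%

The spread in s moves this by about 1.3 percentage points. Both runs were flat by 2.50 h, and the flask has 10 h, so I expected the partner gone.

The forecast gave 45%, within 43.5% to 46.5%, with the stop as "forward and back rates have come level", from “A balanced reversible step”.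

    free catalyst + impurity → spent catalyst (k = 19000 M⁻¹ min⁻¹)
    free catalyst + target ⇌ idle complex (K = 12.0 M⁻¹, k = 2.60 M⁻¹ min⁻¹)
    starting material + free catalyst ⇌ catalyst intermediate A (K = 63.0 M⁻¹, k = 470 M⁻¹ min⁻¹)
    second substrate + free catalyst ⇌ catalyst intermediate B (K = 3800 M⁻¹, k = 420 M⁻¹ min⁻¹)
    coupling partner + catalyst intermediate B → free catalyst + second product (k = 660 M⁻¹ min⁻¹)
    crystals ⇌ target, rate k6*(cs6 - [target]) while solid is left; crystals form when [target] > cs6 (solubility = 5.40 mM, k = 4.40 min⁻¹)
    coupling partner + catalyst intermediate A → free catalyst + target (k = 6200 M⁻¹ min⁻¹)

The flask gave 45.0%, and the stop was this: the coupling partner has run out first, with 0% of its charge left at 10.0 h. With s = 1.02, the flask's b of 54.9% gives a = 54.2%, and starting material stood at 55.0%. In the neighbour with 5.7 × 10⁻⁵ M free catalyst, 56% of the coupling partner remained, and its b of 81.0% gives a = 80.7%, where starting material stood at 79.5%.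

The readings were generated by integration for an exercise, noise included.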